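**Plan**
Retrosynthesis cuts, in this order, the two O-1–C-6 ether bonds of the oxane rings, the two bonds from oxane C-2 to cyclopentane C-2, and the two oxane C-3–C-4 bonds.
Enabling feature: C-5 of each oxane ring carries an exocyclic trisubstituted alkene whose outer CH2 lies on the side of C-6 (the OCH2 carbon) and opposite C-4. The fourteen carbons from one oxane C-2 to the other read the same from either end. A chair orthoester Claisen shift that makes C-3–C-4 gives this geometry, once at each end.
Forward: succinaldehyde plus two alkenyllithiums gives a diol, and a double Johnson–Claisen gives the diester. This becomes the dialdehyde and then the bis(dithiane), which opens first the cis epoxide (half A) and then the trans epoxide (half B). Both oxanes close together in the last step.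
Stereochemistry: one Pd-catalysed deracemisation gives (R)-cyclopent-2-enol. Syn (directed) or anti (steric) epoxidation followed by anti opening with isopropenyl copper gives the two C-5-epimeric epoxides. SN2 opening places cyclopentane C-2 trans to OH, a chelate-controlled syn reduction sets oxane C-2, and the alkene geometry comes from the chair.

Key step: step 4

Locants: oxane O-1, C-2 (bears the cyclopentyl), C-5 (alkylidene), C-6 (OCH2); cyclopentanol C-1 (OH), C-2 (bears the oxane), C-5 (isopropenyl). Half A has OH cis to isopropenyl (written first in the target SMILES); half B has OH trans.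
Assumption: diol 6 is drawn as its meso isomer but used as the meso/dl mixture; the (1S,2S)-diphosphine of step 8 is taken to give (R)-14, as is usual for this ligand class with cycloalkenyl carbonates, and its antipode would be used if the sense were opposite.

**Core**

Step 1
Reactants: 1 2-bromoprop-2-en-1-ol
Product: 2 [(2-bromoprop-2-en-1-yl)oxy](tert-butyl)dimethylsilane
Conditions: TBSCl, imidazole, CH2Cl2, 0 °C to rt
Reagents that add atoms: tert-butyldimethylsilyl chloride, CC(C)(C)[Si](C)(C)Cl
Why: Silylation of a primary alcohol removes the acidic proton before halogen–lithium exchange and gives an ether that tolerates the hot, weakly acidic key step.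

Step 2
Reactants: 3 2,5-dimethoxytetrahydrofuran
Product: 4 butanedial (succinaldehyde)
Conditions: H2O, 90 °C; MeOH/H2O distilled off; CH2Cl2 extraction; used at once
Reagents that add atoms: water, O
Why: Hydrolysis of the cyclic bis(acetal) frees the dialdehyde, which is used fresh because it oligomerises on storage.

Step 3
Reactants: 2 [(2-bromoprop-2-en-1-yl)oxy](tert-butyl)dimethylsilane; 4 butanedial
Product: 6 2,7-bis{[(tert-butyldimethylsilyl)oxy]methyl}octa-1,7-diene-3,6-diol (meso/dl mixture; meso drawn), via 3-silyloxyprop-1-en-2-yllithium 5 (not isolated)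
Conditions: 2 (2.3 equiv), t-BuLi (4.6 equiv), Et2O, −78 °C; 4, −78 to −40 °C; H2O
Reagents that add atoms: none
Why: Bromine–lithium exchange followed by 1,2-addition of the alkenyllithium to both aldehydes; staying at −78 °C suppresses O-to-C silyl migration, and no control of the carbinol centres is needed because step 4 makes them sp2.

Step 4
Reactants: 6 2,7-bis{[(tert-butyldimethylsilyl)oxy]methyl}octa-1,7-diene-3,6-diol; 7 triethyl orthoacetate
Product: 9 diethyl (4Z,8Z)-4,9-bis{[(tert-butyldimethylsilyl)oxy]methyl}dodeca-4,8-dienedioate, via bis(ketene acetal) 8 (not isolated)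
Conditions: 7 (excess, as solvent), EtCO2H (cat.), 140 °C, EtOH distilled off
Reagents that add atoms: none
Why: Acid-catalysed exchange of each carbinol into the orthoester and loss of ethanol give the bis(ketene acetal) 8, and each O-allyl ketene acetal then undergoes a concerted suprafacial [3,3]-sigmatropic shift through a chair, joining the acetate carbon to the terminal methylene (the C-3–C-4 bond of a future oxane) while the double bond moves to C-5=CH. The closest known reaction type is the Johnson orthoester Claisen rearrangement of 2-substituted secondary allylic alcohols to trisubstituted alkenes, run here in two directions on one substrate. No ring is closed and no stereocentre is made; both carbinol centres are erased, so the meso and dl diols converge on one diester. The selectivity needed is alkene geometry: the central chain on the carbinol carbon sits equatorial in the chair, because an axial chain would clash 1,3-diaxially with the ethoxy group of the ketene acetal, and it therefore ends trans to the new CH2CH2CO2Et arm and cis to CH2OSi (Z at both alkenes). The silyloxymethyl group is a spectator on the central allyl carbon, and continuous removal of ethanol drives both ends to completion.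

Step 5
Reactants: 9 diethyl (4Z,8Z)-4,9-bis{[(tert-butyldimethylsilyl)oxy]methyl}dodeca-4,8-dienedioate
Product: 10 (4Z,8Z)-4,9-bis{[(tert-butyldimethylsilyl)oxy]methyl}dodeca-4,8-dienedial
Conditions: i-Bu2AlH (2.2 equiv), toluene, −78 °C; MeOH, then aq. potassium sodium tartrate
Reagents that add atoms: none
Why: Partial ester reduction, in which the aluminium hemiacetal from each ester persists at −78 °C until work-up so that reduction stops at the aldehyde; alkenes and silyl ethers are inert.

Step 6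
Reactants: 10 (4Z,8Z)-4,9-bis{[(tert-butyldimethylsilyl)oxy]methyl}dodeca-4,8-dienedial
Product: 11 2,2'-[(3Z,7Z)-3,8-bis{[(tert-butyldimethylsilyl)oxy]methyl}deca-3,7-diene-1,10-diyl]bis(1,3-dithiane)
Conditions: HS(CH2)3SH (2.4 equiv), MgBr2·OEt2, Et2O, rt
Reagents that add atoms: propane-1,3-dithiol, SCCCS
Why: Lewis-acid thioacetalisation turns both aldehyde carbons (future oxane C-2) into acyl-anion equivalents, and MgBr2·OEt2 is mild enough for the allylic silyl ethers.

**Cyclopentane epoxides (both from one enantiomer of cyclopentenol)**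

Step 7
Reactants: 12 (±)-cyclopent-2-en-1-ol
Product: 13 (±)-cyclopent-2-en-1-yl methyl carbonate
Conditions: ClCO2Me, pyridine, CH2Cl2, 0 °C
Reagents that add atoms: methyl chloroformate, COC(=O)Cl
Why: O-acylation installs the carbonate leaving group required for ionisation by zerovalent palladium.

Step 8
Reactants: 13 (±)-cyclopent-2-en-1-yl methyl carbonate
Product: 14 (R)-cyclopent-2-en-1-ol
Conditions: [Pd(C3H5)Cl]2 (2 mol %), (1S,2S)-N,N'-bis[2-(diphenylphosphino)benzoyl]cyclohexane-1,2-diamine (5 mol %), KHCO3, CH2Cl2/H2O, rt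
Reagents that add atoms: potassium hydrogencarbonate, OC(=O)[O-].[K+]; water, O
Why: Palladium-catalysed asymmetric allylic substitution run as a deracemisation, in which zerovalent palladium ionises both enantiomers to one meso η3-cyclopentenyl complex of divalent palladium, the C2-symmetric ligand steers hydrogencarbonate to one terminus, and loss of CO2 leaves the alcohol whose carbinol carbon becomes cyclopentane C-2 of both halves.

Step 9
Reactants: 14 (R)-cyclopent-2-en-1-ol
Product: 15 (1R,2R,5S)-6-oxabicyclo[3.1.0]hexan-2-ol (epoxide cis to OH)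
Conditions: VO(acac)2 (1 mol %), t-BuOOH, CH2Cl2, 0 °C to rt
Reagents that add atoms: tert-butyl hydroperoxide, CC(C)(C)OO
Why: Hydroxyl-directed epoxidation, in which the vanadium alkoxide delivers the peroxide oxygen to the alkene face syn to the hydroxyl, so both epoxide carbons are set from the carbinol centre.

Step 10
Reactants: 15 (1R,2R,5S)-6-oxabicyclo[3.1.0]hexan-2-ol; 16 isopropenylmagnesium bromide
Product: 17 (1R,2S,3S)-3-(prop-1-en-2-yl)cyclopentane-1,2-diol (cis diol, isopropenyl trans to it)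
Conditions: 16 (3.5 equiv), CuI (20 mol %), THF, −30 to 0 °C; aq. NH4Cl
Reagents that add atoms: none
Why: Copper-catalysed SN2 opening of the epoxide with inversion at the carbon remote from the alkoxide, because the proximal carbon is deactivated inductively by the neighbouring C–O bond, which sets isopropenyl trans to the new hydroxyl (half B relationship).

Step 11
Reactants: 17 (1R,2S,3S)-3-(prop-1-en-2-yl)cyclopentane-1,2-diol
Product: 20 (1S,2S,5R)-2-(prop-1-en-2-yl)-6-oxabicyclo[3.1.0]hexane (epoxide trans to isopropenyl), via cyclic orthoacetate 18 (not isolated), via chloro acetate 19 (not isolated)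
Conditions: MeC(OMe)3, PPTS (cat.), CH2Cl2, rt; Me3SiCl, CH2Cl2, 0 °C to rt; K2CO3, MeOH, rt
Reagents that add atoms: none
Why: One-pot diol-to-epoxide conversion through the acetoxonium ion, in which chloride opens the ion with inversion and the alkoxide freed by methanolysis displaces chloride with a second inversion, so the oxygen stays on the face of the diol and either regioisomeric chloro acetate gives the same epoxide.

Step 12
Reactants: 14 (R)-cyclopent-2-en-1-ol
Product: 21 tert-butyl[(1R)-cyclopent-2-en-1-yloxy]dimethylsilane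
Conditions: TBSCl, imidazole, CH2Cl2, rt
Reagents that add atoms: tert-butyldimethylsilyl chloride, CC(C)(C)[Si](C)(C)Cl
Why: Silylation switches off hydroxyl direction and puts a bulky group on one face of the ring.

Step 13
Reactants: 21 tert-butyl[(1R)-cyclopent-2-en-1-yloxy]dimethylsilane
Product: 22 tert-butyl(dimethyl){[(1R,2R,5R)-6-oxabicyclo[3.1.0]hexan-2-yl]oxy}silane (epoxide trans to OSi)
Conditions: mCPBA, NaHCO3, CH2Cl2, 0 °C
Reagents that add atoms: 3-chloroperoxybenzoic acid, OOC(=O)c1cccc(Cl)c1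
Why: Prilezhaev epoxidation under steric control, with the silyloxy group shielding its own face so the peracid attacks anti to it; any minor cis isomer is removed by chromatography.

Step 14
Reactants: 22 tert-butyl(dimethyl){[(1R,2R,5R)-6-oxabicyclo[3.1.0]hexan-2-yl]oxy}silane; 16 isopropenylmagnesium bromide
Product: 23 (1R,2R,5R)-2-[(tert-butyldimethylsilyl)oxy]-5-(prop-1-en-2-yl)cyclopentan-1-ol
Conditions: 16 (2 equiv), CuI (15 mol %), THF, −30 to 0 °C; aq. NH4Cl
Reagents that add atoms: none
Why: Copper-catalysed anti opening of the epoxide, in which the nucleophile enters on the face that carries the silyloxy group, so the proximal carbon is blocked and attack occurs at the distal carbon, fixing the isopropenyl centre of half A.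

Step 15
Reactants: 23 (1R,2R,5R)-2-[(tert-butyldimethylsilyl)oxy]-5-(prop-1-en-2-yl)cyclopentan-1-ol
Product: 24 (1R,2R,5R)-2-[(tert-butyldimethylsilyl)oxy]-5-(prop-1-en-2-yl)cyclopentyl methanesulfonate
Conditions: MsCl, Et3N, CH2Cl2, 0 °C
Reagents that add atoms: methanesulfonyl chloride, CS(=O)(=O)Cl
Why: Sulfonylation of the secondary alcohol, which stands alone on its ring face, turns the carbinol carbon into an SN2 electrophile.

Step 16
Reactants: 24 (1R,2R,5R)-2-[(tert-butyldimethylsilyl)oxy]-5-(prop-1-en-2-yl)cyclopentyl methanesulfonate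
Product: 25 (1S,2R,5R)-2-(prop-1-en-2-yl)-6-oxabicyclo[3.1.0]hexane (epoxide cis to isopropenyl)
Conditions: n-Bu4NF, THF, 0 °C to rt
Reagents that add atoms: none
Why: Fluoride desilylation frees an alkoxide anti to the mesylate, which displaces it (intramolecular SN2, 3-exo-tet) with inversion so that the oxygen ends cis to isopropenyl, while E2 is disfavoured because both flanking hydrogens are syn to the leaving group.

**Union and end game**

Step 17
Reactants: 11 2,2'-[(3Z,7Z)-3,8-bis{[(tert-butyldimethylsilyl)oxy]methyl}deca-3,7-diene-1,10-diyl]bis(1,3-dithiane); 25 (1S,2R,5R)-2-(prop-1-en-2-yl)-6-oxabicyclo[3.1.0]hexane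
Product: 27 (1S,2S,5R)-2-{2-[(3Z,7Z)-3,8-bis{[(tert-butyldimethylsilyl)oxy]methyl}-10-(1,3-dithian-2-yl)deca-3,7-dien-1-yl]-1,3-dithian-2-yl}-5-(prop-1-en-2-yl)cyclopentan-1-ol, via monolithiated bis(dithiane) 26 (not isolated)
Conditions: 11 (3 equiv), n-BuLi (1 equiv), THF, −25 °C; DMPU, 25 (0.9 equiv), −25 °C to rt; H2O; excess 11 recovered
Reagents that add atoms: none
Why: Corey–Seebach umpolung, in which the dithianyl anion opens the epoxide by SN2 at the carbon remote from the isopropenyl-bearing centre, placing the new C–C bond trans to the retained C–O bond; the excess of symmetrical 11 over base keeps the reaction at one terminus and so tells the two ends apart.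

Step 18
Reactants: 27 half-A mono-adduct; 20 (1S,2S,5R)-2-(prop-1-en-2-yl)-6-oxabicyclo[3.1.0]hexane
Product: 29 bis-adduct in which the dithiane carbon of one terminus carries the (1S,2S,3R)-2-hydroxy-3-(prop-1-en-2-yl)cyclopentyl group (half A) while that of the other terminus carries its (1S,2S,3S) isomer (half B), via dilithio species 28 (not isolated)
Conditions: n-BuLi (2.2 equiv), THF, −25 °C; DMPU, 20 (2 equiv), −25 °C to rt; H2O
Reagents that add atoms: none
Why: A second Corey–Seebach epoxide opening with the lithium alkoxide of half A as a spectator; the isopropenyl group of 20 lies on the face of attack next to the proximal carbon, so the bulky anion can reach only the distal carbon and again gives the trans hydroxy dithiane.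

Step 19
Reactants: 29 bis-adduct
Product: 30 (4Z,8Z)-4,9-bis{[(tert-butyldimethylsilyl)oxy]methyl}-1-[(1S,2S,3R)-2-hydroxy-3-(prop-1-en-2-yl)cyclopentyl]-12-[(1S,2S,3S)-2-hydroxy-3-(prop-1-en-2-yl)cyclopentyl]dodeca-4,8-diene-1,12-dione
Conditions: MeI (excess), CaCO3, MeCN/H2O 9:1, 40 °C
Reagents that add atoms: water, O
Why: Alkylative dithiane hydrolysis, in which S-methylation makes sulfur a leaving group and water delivers the carbonyl oxygen; the buffered, oxidant-free medium spares the alkenes, silyl ethers and β-hydroxy ketones, whose α-carbon already has the more stable trans arrangement.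

Step 20
Reactants: 30 bis(β-hydroxy ketone)
Product: 32 (1R,4Z,8Z,12R)-4,9-bis{[(tert-butyldimethylsilyl)oxy]methyl}-1-[(1R,2S,3R)-2-hydroxy-3-(prop-1-en-2-yl)cyclopentyl]-12-[(1R,2S,3S)-2-hydroxy-3-(prop-1-en-2-yl)cyclopentyl]dodeca-4,8-diene-1,12-diol, via bis(diethylboron chelate) 31 (not isolated)
Conditions: Et2BOMe (2.4 equiv), THF/MeOH 4:1, −78 °C; NaBH4, −78 °C; AcOH, then repeated evaporation from MeOH
Reagents that add atoms: none
Why: Narasaka–Prasad reduction, in which boron ties each ring hydroxyl to its ketone in a six-membered chelate trans-fused to the cyclopentane and axial hydride attack gives the all-equatorial boronate, that is the syn-1,3-diol with R configuration at both future oxane C-2 atoms.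

Step 21
Reactants: 32 bis(silyl ether) tetraol
Product: 33 (1R,4Z,8Z,12R)-4,9-bis(hydroxymethyl)-1-[(1R,2S,3R)-2-hydroxy-3-(prop-1-en-2-yl)cyclopentyl]-12-[(1R,2S,3S)-2-hydroxy-3-(prop-1-en-2-yl)cyclopentyl]dodeca-4,8-diene-1,12-diol
Conditions: n-Bu4NF, THF, rt
Reagents that add atoms: none
Why: Fluoride cleavage of the two primary allylic silyl ethers, with no base-sensitive group left in the molecule.

Step 22
Reactants: 33 hexaol
Product: 35 CNP0267443.2, via bis(allylic mesylate) 34 (not isolated)
Conditions: Ms2O (2.2 equiv), 2,4,6-collidine, CH2Cl2, −20 °C; aqueous wash, crude into THF; NaH (excess), 0 °C to rt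
Reagents that add atoms: none
Why: Selective sulfonylation of the two primary allylic alcohols with a hindered base, followed by a double intramolecular Williamson etherification (6-exo-tet, SN2 at C-6) by the C-2 alkoxides, with the C-2 configuration retained, the alkene geometry untouched, and the ring hydroxyls unable to compete because they would have to form eight-membered rings.

**Compound list**
1 | 2-bromoprop-2-en-1-ol | OCC(Br)=C | starting material
2 | [(2-bromoprop-2-en-1-yl)oxy](tert-butyl)dimethylsilane | C=C(Br)CO[Si](C)(C)C(C)(C)C | intermediate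
3 | 2,5-dimethoxytetrahydrofuran (cis/trans mixture) | COC1CCC(OC)O1 | starting material
4 | butanedial | O=CCCC=O | intermediate
5 | {3-[(tert-butyldimethylsilyl)oxy]prop-1-en-2-yl}lithium | [Li]C(=C)CO[Si](C)(C)C(C)(C)C | intermediate
6 | 2,7-bis{[(tert-butyldimethylsilyl)oxy]methyl}octa-1,7-diene-3,6-diol (meso/dl mixture, (3R,6S) drawn) | C=C(CO[Si](C)(C)C(C)(C)C)[C@H](O)CC[C@H](O)C(=C)CO[Si](C)(C)C(C)(C)C | intermediate
7 | triethyl orthoacetate | CC(OCC)(OCC)OCC | starting material
8 | bis(1-ethoxyvinyl) ether (bis(ketene acetal)) of 6 | C=C(CO[Si](C)(C)C(C)(C)C)[C@H](OC(=C)OCC)CC[C@H](OC(=C)OCC)C(=C)CO[Si](C)(C)C(C)(C)C | intermediate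
9 | diethyl (4Z,8Z)-4,9-bis{[(tert-butyldimethylsilyl)oxy]methyl}dodeca-4,8-dienedioate | CCOC(=O)CC/C(CO[Si](C)(C)C(C)(C)C)=C/CC/C=C(\CO[Si](C)(C)C(C)(C)C)CCC(=O)OCC | intermediate
10 | (4Z,8Z)-4,9-bis{[(tert-butyldimethylsilyl)oxy]methyl}dodeca-4,8-dienedial | O=CCC/C(CO[Si](C)(C)C(C)(C)C)=C/CC/C=C(\CO[Si](C)(C)C(C)(C)C)CCC=O | intermediate
11 | 2,2'-[(3Z,7Z)-3,8-bis{[(tert-butyldimethylsilyl)oxy]methyl}deca-3,7-diene-1,10-diyl]bis(1,3-dithiane) | S1CCCSC1CC/C(CO[Si](C)(C)C(C)(C)C)=C/CC/C=C(\CO[Si](C)(C)C(C)(C)C)CCC1SCCCS1 | intermediate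
12 | (±)-cyclopent-2-en-1-ol | OC1C=CCC1 | starting material
13 | (±)-cyclopent-2-en-1-yl methyl carbonate | COC(=O)OC1C=CCC1 | intermediate
14 | (R)-cyclopent-2-en-1-ol | O[C@H]1C=CCC1 | intermediate
15 | (1R,2R,5S)-6-oxabicyclo[3.1.0]hexan-2-ol | O[C@H]1[C@H]2O[C@H]2CC1 | intermediate
16 | isopropenylmagnesium bromide | C=C(C)[Mg]Br | starting material
17 | (1R,2S,3S)-3-(prop-1-en-2-yl)cyclopentane-1,2-diol | O[C@H]1[C@@H](O)[C@H](C(C)=C)CC1 | intermediate
18 | cyclic methyl orthoacetate of 17 (2-methoxy-2-methyl-1,3-dioxolane, epimers at the orthoester carbon) | COC1(C)O[C@@H]2CC[C@@H](C(C)=C)[C@@H]2O1 | intermediate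
19 | (1S,2S,5S)-2-chloro-5-(prop-1-en-2-yl)cyclopentyl acetate | Cl[C@@H]1[C@@H](OC(C)=O)[C@H](C(C)=C)CC1 | intermediate
20 | (1S,2S,5R)-2-(prop-1-en-2-yl)-6-oxabicyclo[3.1.0]hexane | C=C(C)[C@@H]1CC[C@H]2O[C@@H]12 | intermediate
21 | tert-butyl[(1R)-cyclopent-2-en-1-yloxy]dimethylsilane | CC(C)(C)[Si](C)(C)O[C@H]1C=CCC1 | intermediate
22 | tert-butyl(dimethyl){[(1R,2R,5R)-6-oxabicyclo[3.1.0]hexan-2-yl]oxy}silane | CC(C)(C)[Si](C)(C)O[C@H]1[C@@H]2O[C@@H]2CC1 | intermediate
23 | (1R,2R,5R)-2-[(tert-butyldimethylsilyl)oxy]-5-(prop-1-en-2-yl)cyclopentan-1-ol | CC(C)(C)[Si](C)(C)O[C@H]1[C@H](O)[C@@H](C(C)=C)CC1 | intermediate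
24 | (1R,2R,5R)-2-[(tert-butyldimethylsilyl)oxy]-5-(prop-1-en-2-yl)cyclopentyl methanesulfonate | CC(C)(C)[Si](C)(C)O[C@H]1[C@H](OS(C)(=O)=O)[C@@H](C(C)=C)CC1 | intermediate
25 | (1S,2R,5R)-2-(prop-1-en-2-yl)-6-oxabicyclo[3.1.0]hexane | C=C(C)[C@H]1CC[C@H]2O[C@@H]12 | intermediate
26 | 2-lithio derivative of 11 at one dithiane | [Li]C1(CC/C(CO[Si](C)(C)C(C)(C)C)=C/CC/C=C(\CO[Si](C)(C)C(C)(C)C)CCC2SCCCS2)SCCCS1 | intermediate
27 | half-A mono-adduct (name in step 17) | C=C(C)[C@H]1CC[C@H](C2(CC/C(CO[Si](C)(C)C(C)(C)C)=C/CC/C=C(\CO[Si](C)(C)C(C)(C)C)CCC3SCCCS3)SCCCS2)[C@H]1O | intermediate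
28 | lithium alkoxide of 27 lithiated at the free dithiane | C=C(C)[C@H]1CC[C@H](C2(CC/C(CO[Si](C)(C)C(C)(C)C)=C/CC/C=C(\CO[Si](C)(C)C(C)(C)C)CCC3([Li])SCCCS3)SCCCS2)[C@H]1O[Li] | intermediate
29 | bis-adduct, half A (1S,2S,3R)-cyclopentyl and half B (1S,2S,3S)-cyclopentyl on the two dithiane carbons | C=C(C)[C@H]1CC[C@H](C2(CC/C(CO[Si](C)(C)C(C)(C)C)=C/CC/C=C(\CO[Si](C)(C)C(C)(C)C)CCC3([C@H]4CC[C@@H](C(=C)C)[C@@H]4O)SCCCS3)SCCCS2)[C@H]1O | intermediate
30 | bis(β-hydroxy ketone) (name in step 19) | C=C(C)[C@H]1CC[C@H](C(=O)CC/C(CO[Si](C)(C)C(C)(C)C)=C/CC/C=C(\CO[Si](C)(C)C(C)(C)C)CCC(=O)[C@H]2CC[C@@H](C(=C)C)[C@@H]2O)[C@H]1O | intermediate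
31 | bis(O-diethylboryl) chelate of 30 | C=C(C)[C@H]1CC[C@H](C(=O)CC/C(CO[Si](C)(C)C(C)(C)C)=C/CC/C=C(\CO[Si](C)(C)C(C)(C)C)CCC(=O)[C@H]2CC[C@@H](C(=C)C)[C@@H]2OB(CC)CC)[C@H]1OB(CC)CC | intermediate
32 | bis(silyl ether) tetraol (name in step 20) | C=C(C)[C@H]1CC[C@H]([C@H](O)CC/C(CO[Si](C)(C)C(C)(C)C)=C/CC/C=C(\CO[Si](C)(C)C(C)(C)C)CC[C@H]([C@H]2CC[C@@H](C(=C)C)[C@@H]2O)O)[C@H]1O | intermediate
33 | hexaol (name in step 21) | C=C(C)[C@H]1CC[C@H]([C@H](O)CC/C(CO)=C/CC/C=C(\CO)CC[C@H]([C@H]2CC[C@@H](C(=C)C)[C@@H]2O)O)[C@H]1O | intermediate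
34 | bis(allylic methanesulfonate) of 33 | C=C(C)[C@H]1CC[C@H]([C@H](O)CC/C(COS(C)(=O)=O)=C/CC/C=C(\COS(C)(=O)=O)CC[C@H]([C@H]2CC[C@@H](C(=C)C)[C@@H]2O)O)[C@H]1O | intermediate
35 | (1S,2S,5R)-2-[(2R,5Z)-5-{(4Z)-4-[(6R)-6-[(1S,2S,3S)-2-hydroxy-3-(prop-1-en-2-yl)cyclopentyl]oxan-3-ylidene]butylidene}oxan-2-yl]-5-(prop-1-en-2-yl)cyclopentan-1-ol (CNP0267443.2) | C=C(C)[C@H]1CC[C@H]([C@H]2CC/C(=C/CC/C=C3/CC[C@H]([C@H]4CC[C@@H](C(=C)C)[C@@H]4O)OC3)CO2)[C@H]1O | target

**Totals**
Total step count: 22.
Longest linear sequence: 13 steps (7, 8, 12–22).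

**Steps most likely to fail**

Step 17 (the same applies to step 18). A tertiary dithianyl anion may open a 1,2-disubstituted epoxide too slowly. Metalation of the allylic OCH2 of the silyl ethers or base-induced isomerisation of the epoxide may then compete, and some double reaction may occur. The fallback gives up the anionic opening for a radical cross-electrophile ketone synthesis; it sets out from 9, 25 and 20 and rejoins the route at 30.
- LiOH in THF/H2O turns 9 into the (4Z,8Z)-diacid F1. 2,2'-Dipyridyl disulfide and PPh3 then convert it to the bis(S-pyridin-2-yl thioester) F2.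
- Et3SiCl/NaI in MeCN (Et3SiI formed in situ) opens 25 and 20 at the less hindered carbon. This gives the trans iodo silyl ether of half A F3 and the trans iodo silyl ether of half B F4.
- NiCl2(dme), 4,4'-di-tert-butyl-2,2'-bipyridine and Mn powder in DMA join excess F2 with F3 to the keto thioester F5, and then F5 with F4 to the bis(triethylsilyl ether) diketone F6.
- The cyclopentyl radical should be captured anti to the silyloxy group, and any cis ketone can be equilibrated with mild base.
- AcOH/THF/H2O removes the triethylsilyl groups and gives 30.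

Step 22. Sulfonylation may not discriminate cleanly among six hydroxyl groups, and the allylic sulfonates may ionise or react by SN2' before the ring closes. The fallback changes the protecting-group logic; it sets out from 32 and rejoins at 35.
- 2,2-Dimethoxypropane and PPTS mask both syn-1,3-diols as the bis(acetonide) F7.
- n-Bu4NF frees the bis(allylic alcohol) F8, now the only hydroxyl-bearing sites.
- MsCl, LiCl and 2,4,6-collidine in DMF give the bis(allylic chloride) F9 without transposition.
- 80 % aqueous AcOH removes the acetonides to give the tetraol bis(chloride) F10, and NaH in THF closes both oxanes to 35.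

Step 10. With the free alkoxide on the epoxide face, attack may drift to the proximal epoxide carbon and give the 1,3-diol. The fallback reaches 20 through the enantiomeric anti-epoxide series, where the silyloxy group physically blocks the proximal carbon; it sets out from 13 and rejoins at 20.
- The conditions of step 8 with the (1R,2R)-diphosphine give (S)-cyclopent-2-en-1-ol F11.
- TBSCl gives its silyl ether F12, mCPBA gives the anti epoxide F13, and 16 with CuI gives the alcohol F14, the mirror image of 23.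
- n-Bu4NF gives the trans diol F15, and TsCl in pyridine sulfonylates the less hindered hydroxyl to the monotosylate F16.
- K2CO3 in MeOH lets the remaining alkoxide displace the tosylate to give 20.

**Further compounds**
F1 | step 17 | (4Z,8Z)-4,9-bis{[(tert-butyldimethylsilyl)oxy]methyl}dodeca-4,8-dienedioic acid | OC(=O)CC/C(CO[Si](C)(C)C(C)(C)C)=C/CC/C=C(\CO[Si](C)(C)C(C)(C)C)CCC(=O)O
F2 | step 17 | S,S'-di(pyridin-2-yl) (4Z,8Z)-4,9-bis{[(tert-butyldimethylsilyl)oxy]methyl}dodeca-4,8-dienebis(thioate) | O=C(CC/C(CO[Si](C)(C)C(C)(C)C)=C/CC/C=C(\CO[Si](C)(C)C(C)(C)C)CCC(=O)Sc1ccccn1)Sc1ccccn1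
F3 | step 17 | triethyl{[(1S,2S,5R)-2-iodo-5-(prop-1-en-2-yl)cyclopentyl]oxy}silane | I[C@@H]1[C@@H](O[Si](CC)(CC)CC)[C@@H](C(C)=C)CC1
F4 | step 17 | triethyl{[(1S,2S,5S)-2-iodo-5-(prop-1-en-2-yl)cyclopentyl]oxy}silane | I[C@@H]1[C@@H](O[Si](CC)(CC)CC)[C@H](C(C)=C)CC1
F5 | step 17 | half-A keto S-pyridin-2-yl thioester (triethylsilyl ether) | C=C(C)[C@H]1CC[C@H](C(=O)CC/C(CO[Si](C)(C)C(C)(C)C)=C/CC/C=C(\CO[Si](C)(C)C(C)(C)C)CCC(=O)Sc2ccccn2)[C@H]1O[Si](CC)(CC)CC
F6 | step 17 | bis(triethylsilyl ether) of 30 | C=C(C)[C@H]1CC[C@H](C(=O)CC/C(CO[Si](C)(C)C(C)(C)C)=C/CC/C=C(\CO[Si](C)(C)C(C)(C)C)CCC(=O)[C@H]2CC[C@@H](C(=C)C)[C@@H]2O[Si](CC)(CC)CC)[C@H]1O[Si](CC)(CC)CC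
F7 | step 22 | bis(acetonide) of 32 (each syn-1,3-diol as a 2,2-dimethyl-1,3-dioxane trans-fused to its cyclopentane) | C=C(C)[C@H]1CC[C@H]2[C@H]1OC(C)(C)O[C@@H]2CC/C(CO[Si](C)(C)C(C)(C)C)=C/CC/C=C(\CO[Si](C)(C)C(C)(C)C)CC[C@H]3OC(C)(C)O[C@@H]4[C@@H]3CC[C@H]4C(C)=C
F8 | step 22 | bis(acetonide) bis(allylic alcohol) | C=C(C)[C@H]1CC[C@H]2[C@H]1OC(C)(C)O[C@@H]2CC/C(CO)=C/CC/C=C(\CO)CC[C@H]3OC(C)(C)O[C@@H]4[C@@H]3CC[C@H]4C(C)=C
F9 | step 22 | bis(acetonide) bis(allylic chloride) | C=C(C)[C@H]1CC[C@H]2[C@H]1OC(C)(C)O[C@@H]2CC/C(CCl)=C/CC/C=C(\CCl)CC[C@H]3OC(C)(C)O[C@@H]4[C@@H]3CC[C@H]4C(C)=C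
F10 | step 22 | tetraol bis(allylic chloride) | C=C(C)[C@H]1CC[C@H]([C@H](O)CC/C(CCl)=C/CC/C=C(\CCl)CC[C@H]([C@H]2CC[C@@H](C(=C)C)[C@@H]2O)O)[C@H]1O
F11 | step 10 | (S)-cyclopent-2-en-1-ol | O[C@@H]1C=CCC1
F12 | step 10 | tert-butyl[(1S)-cyclopent-2-en-1-yloxy]dimethylsilane | CC(C)(C)[Si](C)(C)O[C@@H]1C=CCC1
F13 | step 10 | tert-butyl(dimethyl){[(1S,2S,5S)-6-oxabicyclo[3.1.0]hexan-2-yl]oxy}silane | CC(C)(C)[Si](C)(C)O[C@@H]1[C@H]2O[C@H]2CC1
F14 | step 10 | (1S,2S,5S)-2-[(tert-butyldimethylsilyl)oxy]-5-(prop-1-en-2-yl)cyclopentan-1-ol | CC(C)(C)[Si](C)(C)O[C@@H]1[C@@H](O)[C@H](C(C)=C)CC1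
F15 | step 10 | (1S,2S,3S)-3-(prop-1-en-2-yl)cyclopentane-1,2-diol | O[C@@H]1[C@@H](O)[C@H](C(C)=C)CC1
F16 | step 10 | (1S,2S,3S)-2-hydroxy-3-(prop-1-en-2-yl)cyclopentyl 4-methylbenzenesulfonate | Cc1ccc(cc1)S(=O)(=O)O[C@@H]1[C@@H](O)[C@H](C(C)=C)CC1
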